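**Plan**

- Retrosynthesis: the 22 O‑benzyl groups are cut first, then the C4–C8 bond between the upper epicatechin gallate and the central unit, then the gallate ester C–O bonds of the central and lower units, then the C4–C8 bond between the central unit and catechin. In the central epigallocatechin unit, ring C is opened at O1–C8a and the chain is cut at C4–C4a and C2–C3.
- Forward: C2–C3 (alkoxyallylboration) and C4–C4a (aryllithium addition) give the open chain. Ring C of the central unit is closed by O1–C8a SNAr to a flavan‑3,4‑diol, whose C4 cation is joined to C8 of benzylated catechin. After galloylation, the C4 cation of the upper unit is joined to C8 of the central ring A, and hydrogenolysis ends the route.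
- Stereochemistry: the upper and lower units come from (−)‑epicatechin and (+)‑catechin. Central C2/C3 are set syn by the isopinocampheyl‑controlled alkoxyallylboration and pass unchanged through the ring closure, because the C2–O bond is never broken, so syn becomes 2,3‑cis. Both interflavan C4 centres arise by attack on flavan‑4‑yl cations trans to the C3 oxygen (4β).
- Enabling feature: ring A of the central unit is a phloroglucinol ring whose oxygens at C5, C7 and C8a are mutually meta. A fluorine at C8a is therefore meta to both benzyloxy groups, and the Meisenheimer charge falls on C4a, C6 and C8. The C2 oxygen lies in the chain O–C2–C3–C4–C4a–C8a, the geometry of a six‑membered closure.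

Key step: step 12

Remark: the target is read as epicatechin 3‑O‑gallate‑(4β→8)‑epigallocatechin 3‑O‑gallate‑(4β→8)‑catechin 3‑O‑gallate (lower unit 2R,3S, 2,3‑trans); compounds 19 and 22–25 are carried as epimer mixtures at a carbon that is cleaved (19) or ionised (22–25) later.

**Step 1**
Reactants: 1 (−)-epicatechin
Product: 2 5,7,3',4'-tetra-O-benzyl-(−)-epicatechin
Conditions: BnBr (4.4 equiv), K2CO3, DMF, 0 °C to rt
Reagents that add atoms: benzyl bromide, BrCc1ccccc1
Why: Williamson etherification; the four phenols are alkylated by carbonate base in preference to the secondary 3‑OH, and no stereocentre is touched.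

**Step 2**
Reactants: 2 5,7,3',4'-tetra-O-benzyl-(−)-epicatechin
Product: 3 4β-(2-ethoxyethoxy)-5,7,3',4'-tetra-O-benzyl-(−)-epicatechin
Conditions: DDQ (2 equiv), 2-ethoxyethanol (5 equiv), CH2Cl2, rt
Reagents that add atoms: 2-ethoxyethanol, CCOCCO
Why: DDQ benzylic oxidation; hydride abstraction at C4 gives the 5,7‑dialkoxy‑stabilised flavan‑4‑yl cation, which the alcohol should capture on the β face, trans to the 3‑OH and the 2‑aryl group.

**Step 3**
Reactants: 3 4β-(2-ethoxyethoxy)-5,7,3',4'-tetra-O-benzyl-(−)-epicatechin; 4 3,4,5-tris(benzyloxy)benzoic acid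
Product: 5 4β-(2-ethoxyethoxy)-5,7,3',4'-tetra-O-benzyl-(−)-epicatechin 3-O-[3,4,5-tris(benzyloxy)benzoate]
Conditions: DCC, DMAP, CH2Cl2, rt
Reagents that add atoms: none
Why: Steglich esterification of the secondary 3‑OH; the C4 acetal‑type ether is stable to these neutral conditions and no stereocentre is involved.

**Step 4**
Reactants: 6 (+)-catechin
Product: 7 5,7,3',4'-tetra-O-benzyl-(+)-catechin
Conditions: BnBr (4.4 equiv), K2CO3, DMF, 0 °C to rt
Reagents that add atoms: benzyl bromide, BrCc1ccccc1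
Why: Williamson etherification of the four phenols, as in step 1.

**Step 5**
Reactants: 8 1,3,5-trifluorobenzene
Product: 9 1,3-bis(benzyloxy)-5-fluorobenzene
Conditions: BnOH (2.1 equiv), NaH (2.2 equiv), NMP, 0 to 90 °C
Reagents that add atoms: benzyl alcohol, OCc1ccccc1
Why: twofold SNAr by benzyl oxide; each fluorine is activated by the two meta fluorines or alkoxy groups, and the third substitution is the slowest, so the stoichiometry should stop the reaction at the difluoride‑displaced stage.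

**Step 6**
Reactants: 9 1,3-bis(benzyloxy)-5-fluorobenzene
Product: 10 1,5-bis(benzyloxy)-2-bromo-3-fluorobenzene
Conditions: NBS (1.0 equiv), MeCN, 0 °C
Reagents that add atoms: N-bromosuccinimide, BrN1C(=O)CCC1=O
Why: electrophilic aromatic bromination; the position ortho to fluorine and para to a benzyloxy group should be favoured over the more hindered position between the two benzyloxy groups, which fixes the later site of the carbon chain.

**Step 7**
Reactants: 11 3,4,5-tris(benzyloxy)benzaldehyde; 12 allyl methoxymethyl ether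
Product: 17 (1R,2R)-2-(methoxymethoxy)-1-[3,4,5-tris(benzyloxy)phenyl]but-3-en-1-ol, via lithiated allyl ether 13 (not isolated), via borate complex 14 (not isolated), via allylborane 15 (not isolated), via borinate 16 (not isolated)
Conditions: 12, s-BuLi, THF, −78 °C; (−)-Ipc2BOMe; BF3·OEt2; then 11, −78 °C; NaOH, H2O2, 0 °C to rt
Reagents that add atoms: none
Why: Brown asymmetric alkoxyallylboration through a chair Zimmerman–Traxler transition state; the Z geometry of the allylborane gives the syn relation of the two oxygens, and the isopinocampheyl groups from (+)‑α‑pinene direct attack to the Si face of the aldehyde, giving the (1R,2R) product with the future C3 oxygen already capped and the future C2 oxygen free.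

**Step 8**
Reactants: 17 (1R,2R)-2-(methoxymethoxy)-1-[3,4,5-tris(benzyloxy)phenyl]but-3-en-1-ol
Product: 18 tert-butyl{[(1R,2R)-2-(methoxymethoxy)-1-[3,4,5-tris(benzyloxy)phenyl]but-3-en-1-yl]oxy}dimethylsilane
Conditions: TBSCl, imidazole, DMF, rt to 40 °C
Reagents that add atoms: tert-butyldimethylsilyl chloride, CC(C)(C)[Si](C)(C)Cl
Why: silylation of the benzylic alcohol, needed so that the next two steps meet no free β‑hydroxy aldehyde; the configuration is unchanged.

**Step 9**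
Reactants: 18 tert-butyl{[(1R,2R)-2-(methoxymethoxy)-1-[3,4,5-tris(benzyloxy)phenyl]but-3-en-1-yl]oxy}dimethylsilane
Product: 20 (2S,3R)-3-[(tert-butyldimethylsilyl)oxy]-2-(methoxymethoxy)-3-[3,4,5-tris(benzyloxy)phenyl]propanal, via diol 19 (not isolated)
Conditions: OsO4 (cat.), NaIO4, 2,6-lutidine, dioxane/H2O, rt
Reagents that add atoms: osmium tetroxide, O=[Os](=O)(=O)=O; sodium periodate, [Na+].[O-]I(=O)(=O)=O
Why: Lemieux–Johnson oxidative cleavage of the terminal alkene; the buffered, ozone‑free conditions spare the electron‑rich arenes and should leave the α‑alkoxy stereocentre intact.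

**Step 10**
Reactants: 10 1,5-bis(benzyloxy)-2-bromo-3-fluorobenzene; 20 (2S,3R)-3-[(tert-butyldimethylsilyl)oxy]-2-(methoxymethoxy)-3-[3,4,5-tris(benzyloxy)phenyl]propanal
Product: 22 (1RS,2R,3R)-1-[2,4-bis(benzyloxy)-6-fluorophenyl]-3-[(tert-butyldimethylsilyl)oxy]-2-(methoxymethoxy)-3-[3,4,5-tris(benzyloxy)phenyl]propan-1-ol, via aryllithium 21 (not isolated)
Conditions: 10, n-BuLi, THF, −78 °C; then 20, −78 °C; H2O
Reagents that add atoms: none
Why: bromine–lithium exchange followed by 1,2‑addition to the aldehyde forms the C4–C4a bond and installs the C4 oxygen that later serves as leaving group; the new carbinol centre need not be controlled because it is ionised in step 13.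

**Step 11**
Reactants: 22 (1RS,2R,3R)-1-[2,4-bis(benzyloxy)-6-fluorophenyl]-3-[(tert-butyldimethylsilyl)oxy]-2-(methoxymethoxy)-3-[3,4,5-tris(benzyloxy)phenyl]propan-1-ol
Product: 23 (1RS,2S,3R)-1-[2,4-bis(benzyloxy)-6-fluorophenyl]-2-(methoxymethoxy)-3-[3,4,5-tris(benzyloxy)phenyl]propane-1,3-diol
Conditions: TBAF, THF, 0 °C to rt
Reagents that add atoms: none
Why: fluoride desilylation frees the future ring oxygen under non‑acidic conditions that do not ionise the activated benzylic C4–OH.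

**Step 12**
Reactants: 23 (1RS,2S,3R)-1-[2,4-bis(benzyloxy)-6-fluorophenyl]-2-(methoxymethoxy)-3-[3,4,5-tris(benzyloxy)phenyl]propane-1,3-diol
Product: 25 (2R,3R,4RS)-5,7-bis(benzyloxy)-3-(methoxymethoxy)-2-[3,4,5-tris(benzyloxy)phenyl]chroman-4-ol, via dipotassium dialkoxide 24 (not isolated)
Conditions: KH (3 equiv), 18-crown-6 (cat.), THF, 0 °C to reflux; H2O
Reagents that add atoms: none
Why: KH converts both hydroxyls into potassium alkoxides (24); the C2 alkoxide adds to C8a of ring A to give a Meisenheimer anion with its charge on C4a, C6 and C8, and loss of fluoride restores the arene (addition–elimination SNAr). The closest known reaction type is the intramolecular SNAr oxycyclisation of 2‑fluoroaryl‑substituted alkoxides to chromans, including fluoroarenes that carry meta alkoxy groups. Only ring C is closed, through the O1–C8a bond in a 6‑exo‑trig mode; the C4 alkoxide could only form a four‑membered ring and the C3 oxygen is capped as its methoxymethyl ether, so the five‑membered alternative is excluded. No new stereocentre is formed: the nucleophile is the C2 oxygen and no bond to C2 or C3 is broken, so the syn relation from step 7 becomes the 2,3‑cis relation of the ring. The step needs substitution at the one C–F carbon and tolerance of an electron‑rich ring; the single fluorine secures the first, and the meta position of both benzyloxy groups, which stabilise the anion inductively without donating to C8a, secures the second, while C8 stays unsubstituted for step 16.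

**Step 13**
Reactants: 25 (2R,3R,4RS)-5,7-bis(benzyloxy)-3-(methoxymethoxy)-2-[3,4,5-tris(benzyloxy)phenyl]chroman-4-ol; 7 5,7,3',4'-tetra-O-benzyl-(+)-catechin
Product: 26 5,7,3',4',5'-penta-O-benzyl-3-O-(methoxymethyl)epigallocatechin-(4β→8)-5,7,3',4'-tetra-O-benzylcatechin
Conditions: 7 (4 equiv), BF3·OEt2 (0.5 equiv), 4 Å molecular sieves, CH2Cl2, −78 to −30 °C
Reagents that add atoms: none
Why: Lewis‑acid‑promoted Friedel–Crafts coupling through the flavan‑4‑yl cation; both C4 epimers of 25 converge on one cation, C8 of the catechin ring A attacks on the β face, trans to the α‑oriented C3 oxygen and C2 aryl group, and the excess nucleophile suppresses self‑condensation.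

**Step 14**
Reactants: 26 5,7,3',4',5'-penta-O-benzyl-3-O-(methoxymethyl)epigallocatechin-(4β→8)-5,7,3',4'-tetra-O-benzylcatechin
Product: 27 5,7,3',4',5'-penta-O-benzylepigallocatechin-(4β→8)-5,7,3',4'-tetra-O-benzylcatechin
Conditions: ZnBr2 (1 equiv), n-PrSH (2 equiv), CH2Cl2, 0 °C, short reaction time
Reagents that add atoms: none
Why: Lewis‑acid‑assisted transfer of the methoxymethyl group to the thiol, a mild acetal cleavage expected to spare the benzyl ethers and, at 0 °C, the interflavan bond.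

**Step 15**
Reactants: 27 5,7,3',4',5'-penta-O-benzylepigallocatechin-(4β→8)-5,7,3',4'-tetra-O-benzylcatechin; 4 3,4,5-tris(benzyloxy)benzoic acid
Product: 28 5,7,3',4',5'-penta-O-benzylepigallocatechin-(4β→8)-5,7,3',4'-tetra-O-benzylcatechin 3,3''-bis-O-[3,4,5-tris(benzyloxy)benzoate]
Conditions: 4 (4 equiv), DCC, DMAP, CH2Cl2, rt to 40 °C
Reagents that add atoms: none
Why: twofold Steglich esterification of the two secondary 3‑hydroxyls, done at the dimer stage where the axial central 3‑OH is still accessible.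

**Step 16**
Reactants: 28 5,7,3',4',5'-penta-O-benzylepigallocatechin-(4β→8)-5,7,3',4'-tetra-O-benzylcatechin 3,3''-bis-O-[3,4,5-tris(benzyloxy)benzoate]; 5 4β-(2-ethoxyethoxy)-5,7,3',4'-tetra-O-benzyl-(−)-epicatechin 3-O-[3,4,5-tris(benzyloxy)benzoate]
Product: 29 docosa-O-benzyl ether of epicatechin 3-O-gallate-(4β→8)-epigallocatechin 3-O-gallate-(4β→8)-catechin 3-O-gallate
Conditions: 28 (1.5 equiv), TMSOTf (cat.), CH2Cl2, −78 to −40 °C
Reagents that add atoms: none
Why: TMSOTf‑catalysed flavan‑4‑yl cation coupling; the 3‑O‑acyl group shields the α face by acyloxonium participation so that attack is 4β, and C8 of the central ring A (between O1 and the C7 benzyloxy group) is the most reactive open site of the dimer.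

**Step 17**
Reactants: 29 docosa-O-benzyl ether of epicatechin 3-O-gallate-(4β→8)-epigallocatechin 3-O-gallate-(4β→8)-catechin 3-O-gallate
Product: 30 epicatechin 3-O-gallate-(4β→8)-epigallocatechin 3-O-gallate-(4β→8)-catechin 3-O-gallate (CNP0321910.1)
Conditions: H2 (1 atm), Pd(OH)2/C, THF/MeOH/H2O, rt
Reagents that add atoms: none
Why: global hydrogenolysis of the 22 benzyl ethers under neutral conditions, which should leave the gallate esters, the interflavan bonds and all stereocentres untouched.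

**Compound list**

1 | (−)-epicatechin | C1c2c(O)cc(O)cc2O[C@H](c2ccc(O)c(O)c2)[C@@H]1O | starting material
2 | 5,7,3',4'-tetra-O-benzyl-(−)-epicatechin | C1c2c(OCc5ccccc5)cc(OCc5ccccc5)cc2O[C@H](c2ccc(OCc5ccccc5)c(OCc5ccccc5)c2)[C@@H]1O | intermediate
3 | 4β-(2-ethoxyethoxy)-5,7,3',4'-tetra-O-benzyl-(−)-epicatechin (2R,3R,4S) | CCOCCO[C@H]1c2c(OCc5ccccc5)cc(OCc5ccccc5)cc2O[C@H](c2ccc(OCc5ccccc5)c(OCc5ccccc5)c2)[C@@H]1O | intermediate
4 | 3,4,5-tris(benzyloxy)benzoic acid | OC(=O)c1cc(OCc5ccccc5)c(OCc5ccccc5)c(OCc5ccccc5)c1 | starting material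
5 | 4β-(2-ethoxyethoxy)-5,7,3',4'-tetra-O-benzyl-(−)-epicatechin 3-O-[3,4,5-tris(benzyloxy)benzoate] | CCOCCO[C@H]1c2c(OCc5ccccc5)cc(OCc5ccccc5)cc2O[C@H](c2ccc(OCc5ccccc5)c(OCc5ccccc5)c2)[C@@H]1OC(=O)c1cc(OCc5ccccc5)c(OCc5ccccc5)c(OCc5ccccc5)c1 | intermediate
6 | (+)-catechin | C1c2c(O)cc(O)cc2O[C@H](c2ccc(O)c(O)c2)[C@H]1O | starting material
7 | 5,7,3',4'-tetra-O-benzyl-(+)-catechin | C1c2c(OCc5ccccc5)cc(OCc5ccccc5)cc2O[C@H](c2ccc(OCc5ccccc5)c(OCc5ccccc5)c2)[C@H]1O | intermediate
8 | 1,3,5-trifluorobenzene | Fc1cc(F)cc(F)c1 | starting material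
9 | 1,3-bis(benzyloxy)-5-fluorobenzene | Fc1cc(OCc5ccccc5)cc(OCc5ccccc5)c1 | intermediate
10 | 1,5-bis(benzyloxy)-2-bromo-3-fluorobenzene | Fc1cc(OCc5ccccc5)cc(OCc5ccccc5)c1Br | intermediate
11 | 3,4,5-tris(benzyloxy)benzaldehyde | O=Cc1cc(OCc5ccccc5)c(OCc5ccccc5)c(OCc5ccccc5)c1 | starting material
12 | allyl methoxymethyl ether | C=CCOCOC | starting material
13 | (Z)-3-(methoxymethoxy)allyllithium (formed in the flask) | [Li]C/C=C\OCOC | intermediate
14 | lithium [(Z)-3-(methoxymethoxy)allyl](methoxy)bis(isopinocampheyl)borate, isopinocampheyl groups from (+)-α-pinene (formed in the flask) | [Li+].CO[B-](C/C=C\OCOC)([C@@H]1C[C@@H]2C[C@H]([C@H]1C)C2(C)C)[C@@H]1C[C@@H]2C[C@H]([C@H]1C)C2(C)C | intermediate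
15 | [(Z)-3-(methoxymethoxy)allyl]bis(isopinocampheyl)borane (formed in the flask) | COCO/C=C\CB([C@@H]1C[C@@H]2C[C@H]([C@H]1C)C2(C)C)[C@@H]1C[C@@H]2C[C@H]([C@H]1C)C2(C)C | intermediate
16 | bis(isopinocampheyl)borinate of 17 (formed in the flask) | C=C[C@@H](OCOC)[C@H](OB([C@@H]1C[C@@H]2C[C@H]([C@H]1C)C2(C)C)[C@@H]1C[C@@H]2C[C@H]([C@H]1C)C2(C)C)c1cc(OCc5ccccc5)c(OCc5ccccc5)c(OCc5ccccc5)c1 | intermediate
17 | (1R,2R)-2-(methoxymethoxy)-1-[3,4,5-tris(benzyloxy)phenyl]but-3-en-1-ol (syn) | C=C[C@@H](OCOC)[C@H](O)c1cc(OCc5ccccc5)c(OCc5ccccc5)c(OCc5ccccc5)c1 | intermediate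
18 | tert-butyl{[(1R,2R)-2-(methoxymethoxy)-1-[3,4,5-tris(benzyloxy)phenyl]but-3-en-1-yl]oxy}dimethylsilane | C=C[C@@H](OCOC)[C@H](O[Si](C)(C)C(C)(C)C)c1cc(OCc5ccccc5)c(OCc5ccccc5)c(OCc5ccccc5)c1 | intermediate
19 | (2RS,3R,4R)-4-[(tert-butyldimethylsilyl)oxy]-3-(methoxymethoxy)-4-[3,4,5-tris(benzyloxy)phenyl]butane-1,2-diol (formed in the flask) | OCC(O)[C@@H](OCOC)[C@H](O[Si](C)(C)C(C)(C)C)c1cc(OCc5ccccc5)c(OCc5ccccc5)c(OCc5ccccc5)c1 | intermediate
20 | (2S,3R)-3-[(tert-butyldimethylsilyl)oxy]-2-(methoxymethoxy)-3-[3,4,5-tris(benzyloxy)phenyl]propanal | O=C[C@@H](OCOC)[C@H](O[Si](C)(C)C(C)(C)C)c1cc(OCc5ccccc5)c(OCc5ccccc5)c(OCc5ccccc5)c1 | intermediate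
21 | [2,4-bis(benzyloxy)-6-fluorophenyl]lithium (formed in the flask) | [Li]c1c(F)cc(OCc5ccccc5)cc1OCc5ccccc5 | intermediate
22 | (1RS,2R,3R)-1-[2,4-bis(benzyloxy)-6-fluorophenyl]-3-[(tert-butyldimethylsilyl)oxy]-2-(methoxymethoxy)-3-[3,4,5-tris(benzyloxy)phenyl]propan-1-ol | OC(c1c(F)cc(OCc5ccccc5)cc1OCc5ccccc5)[C@@H](OCOC)[C@H](O[Si](C)(C)C(C)(C)C)c1cc(OCc5ccccc5)c(OCc5ccccc5)c(OCc5ccccc5)c1 | intermediate
23 | (1RS,2S,3R)-1-[2,4-bis(benzyloxy)-6-fluorophenyl]-2-(methoxymethoxy)-3-[3,4,5-tris(benzyloxy)phenyl]propane-1,3-diol | OC(c1c(F)cc(OCc5ccccc5)cc1OCc5ccccc5)[C@@H](OCOC)[C@H](O)c1cc(OCc5ccccc5)c(OCc5ccccc5)c(OCc5ccccc5)c1 | intermediate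
24 | dipotassium 1,3-dialkoxide of 23 (formed in the flask) | [K+].[K+].[O-]C(c1c(F)cc(OCc5ccccc5)cc1OCc5ccccc5)[C@@H](OCOC)[C@H]([O-])c1cc(OCc5ccccc5)c(OCc5ccccc5)c(OCc5ccccc5)c1 | intermediate
25 | (2R,3R,4RS)-5,7-bis(benzyloxy)-3-(methoxymethoxy)-2-[3,4,5-tris(benzyloxy)phenyl]chroman-4-ol (2,3-cis) | COCO[C@@H]1C(O)c2c(OCc5ccccc5)cc(OCc5ccccc5)cc2O[C@@H]1c1cc(OCc5ccccc5)c(OCc5ccccc5)c(OCc5ccccc5)c1 | intermediate
26 | 5,7,3',4',5'-penta-O-benzyl-3-O-(methoxymethyl)epigallocatechin-(4β→8)-5,7,3',4'-tetra-O-benzylcatechin | COCO[C@@H]1[C@@H](c2c(OCc5ccccc5)cc(OCc5ccccc5)c3c2O[C@H](c2ccc(OCc5ccccc5)c(OCc5ccccc5)c2)[C@@H](O)C3)c2c(OCc5ccccc5)cc(OCc5ccccc5)cc2O[C@@H]1c1cc(OCc5ccccc5)c(OCc5ccccc5)c(OCc5ccccc5)c1 | intermediate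
27 | 5,7,3',4',5'-penta-O-benzylepigallocatechin-(4β→8)-5,7,3',4'-tetra-O-benzylcatechin | O[C@@H]1[C@@H](c2c(OCc5ccccc5)cc(OCc5ccccc5)c3c2O[C@H](c2ccc(OCc5ccccc5)c(OCc5ccccc5)c2)[C@@H](O)C3)c2c(OCc5ccccc5)cc(OCc5ccccc5)cc2O[C@@H]1c1cc(OCc5ccccc5)c(OCc5ccccc5)c(OCc5ccccc5)c1 | intermediate
28 | 5,7,3',4',5'-penta-O-benzylepigallocatechin-(4β→8)-5,7,3',4'-tetra-O-benzylcatechin 3,3''-bis-O-[3,4,5-tris(benzyloxy)benzoate] | O=C(O[C@@H]1[C@@H](c2c(OCc5ccccc5)cc(OCc5ccccc5)c3c2O[C@H](c2ccc(OCc5ccccc5)c(OCc5ccccc5)c2)[C@@H](OC(=O)c2cc(OCc5ccccc5)c(OCc5ccccc5)c(OCc5ccccc5)c2)C3)c2c(OCc5ccccc5)cc(OCc5ccccc5)cc2O[C@@H]1c1cc(OCc5ccccc5)c(OCc5ccccc5)c(OCc5ccccc5)c1)c1cc(OCc5ccccc5)c(OCc5ccccc5)c(OCc5ccccc5)c1 | intermediate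
29 | docosa-O-benzyl ether of epicatechin 3-O-gallate-(4β→8)-epigallocatechin 3-O-gallate-(4β→8)-catechin 3-O-gallate | O=C(O[C@@H]1[C@@H](c2c(OCc5ccccc5)cc(OCc5ccccc5)c3c2O[C@H](c2ccc(OCc5ccccc5)c(OCc5ccccc5)c2)[C@@H](OC(=O)c2cc(OCc5ccccc5)c(OCc5ccccc5)c(OCc5ccccc5)c2)C3)c2c(OCc5ccccc5)cc(OCc5ccccc5)c([C@H]3c4c(OCc5ccccc5)cc(OCc5ccccc5)cc4O[C@H](c4ccc(OCc5ccccc5)c(OCc5ccccc5)c4)[C@@H]3OC(=O)c3cc(OCc5ccccc5)c(OCc5ccccc5)c(OCc5ccccc5)c3)c2O[C@@H]1c1cc(OCc5ccccc5)c(OCc5ccccc5)c(OCc5ccccc5)c1)c1cc(OCc5ccccc5)c(OCc5ccccc5)c(OCc5ccccc5)c1 | intermediate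
30 | epicatechin 3-O-gallate-(4β→8)-epigallocatechin 3-O-gallate-(4β→8)-catechin 3-O-gallate (CNP0321910.1) | O=C(O[C@@H]1[C@@H](c2c(O)cc(O)c3c2O[C@H](c2ccc(O)c(O)c2)[C@@H](OC(=O)c2cc(O)c(O)c(O)c2)C3)c2c(O)cc(O)c([C@H]3c4c(O)cc(O)cc4O[C@H](c4ccc(O)c(O)c4)[C@@H]3OC(=O)c3cc(O)c(O)c(O)c3)c2O[C@@H]1c1cc(O)c(O)c(O)c1)c1cc(O)c(O)c(O)c1 | target

**Count and risks**

Total step count: 17. Longest linear sequence: 11 steps (steps 7 to 17).

Steps most likely to fail:

Step 12. The substitution at the electron‑rich fluoroarene may be slow enough that the dialkoxide is consumed by other base‑induced processes before ring closure, or closure may stop at partial conversion. The fallback replaces the SNAr by a copper‑catalysed Ullmann‑type etherification of an aryl bromide; it sets out from aldehyde 20 and returns to the route at 25. Commercial 1,3-bis(benzyloxy)-5-bromobenzene would be iodinated (NIS, cat. CF3CO2H, MeCN) to 1,5-bis(benzyloxy)-3-bromo-2-iodobenzene F1. Selective iodine–magnesium exchange (iPrMgCl·LiCl, THF, −40 °C) and addition to 20 should give the bromo carbinol (1RS,2R,3R)-1-[2,4-bis(benzyloxy)-6-bromophenyl]-3-[(tert-butyldimethylsilyl)oxy]-2-(methoxymethoxy)-3-[3,4,5-tris(benzyloxy)phenyl]propan-1-ol F2. TBAF would give the bromo diol (1RS,2S,3R)-1-[2,4-bis(benzyloxy)-6-bromophenyl]-2-(methoxymethoxy)-3-[3,4,5-tris(benzyloxy)phenyl]propane-1,3-diol F3. CuI, 3,4,7,8-tetramethyl-1,10-phenanthroline and Cs2CO3 in toluene at 110 °C would then close the same O1–C8a bond with retention at C2 to give 25.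

Step 16. Capture of the cation by C8 of the bulky digalloylated dimer may be retarded, so that self‑condensation of the electrophile, attack at a C6 position, or acid‑induced scission and scrambling of the existing interflavan bond compete. The fallback changes the order of events so that the coupling is run on the less encumbered, ester‑free partners; it sets out from 27 and 3 and returns at 29. Dimer diol 27 (excess) and the non‑acylated electrophile 3 would be coupled (TMSOTf, CH2Cl2, −78 °C; 4β attack under control of the 2,3‑cis ring) to the trimer triol 5,7,3',4'-tetra-O-benzylepicatechin-(4β→8)-5,7,3',4',5'-penta-O-benzylepigallocatechin-(4β→8)-5,7,3',4'-tetra-O-benzylcatechin F4. Threefold Steglich esterification with acid 4 (DCC, DMAP, CH2Cl2) would then give 29.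

Step 10. The ortho‑fluoroaryllithium may lose LiF to an aryne on slight warming, and the basic reagent may enolise the α‑alkoxy aldehyde, which would epimerise the future C3. The fallback replaces the preformed organolithium by a non‑basic chromium‑mediated Nozaki–Hiyama–Kishi coupling; it sets out from 9 and 20 and returns at 22. Fluoroarene 9 would be iodinated (NIS, cat. CF3CO2H, MeCN) to 1,5-bis(benzyloxy)-3-fluoro-2-iodobenzene F5, which with CrCl2 and catalytic NiCl2 in DMF/THF at rt should add to 20 to give 22.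

**Further compounds**

F1 | step 12 | 1,5-bis(benzyloxy)-3-bromo-2-iodobenzene | Brc1cc(OCc5ccccc5)cc(OCc5ccccc5)c1I
F2 | step 12 | (1RS,2R,3R)-1-[2,4-bis(benzyloxy)-6-bromophenyl]-3-[(tert-butyldimethylsilyl)oxy]-2-(methoxymethoxy)-3-[3,4,5-tris(benzyloxy)phenyl]propan-1-ol | OC(c1c(Br)cc(OCc5ccccc5)cc1OCc5ccccc5)[C@@H](OCOC)[C@H](O[Si](C)(C)C(C)(C)C)c1cc(OCc5ccccc5)c(OCc5ccccc5)c(OCc5ccccc5)c1
F3 | step 12 | (1RS,2S,3R)-1-[2,4-bis(benzyloxy)-6-bromophenyl]-2-(methoxymethoxy)-3-[3,4,5-tris(benzyloxy)phenyl]propane-1,3-diol | OC(c1c(Br)cc(OCc5ccccc5)cc1OCc5ccccc5)[C@@H](OCOC)[C@H](O)c1cc(OCc5ccccc5)c(OCc5ccccc5)c(OCc5ccccc5)c1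
F4 | step 16 | 5,7,3',4'-tetra-O-benzylepicatechin-(4β→8)-5,7,3',4',5'-penta-O-benzylepigallocatechin-(4β→8)-5,7,3',4'-tetra-O-benzylcatechin | O[C@@H]1[C@@H](c2c(OCc5ccccc5)cc(OCc5ccccc5)c3c2O[C@H](c2ccc(OCc5ccccc5)c(OCc5ccccc5)c2)[C@@H](O)C3)c2c(OCc5ccccc5)cc(OCc5ccccc5)c([C@H]3c4c(OCc5ccccc5)cc(OCc5ccccc5)cc4O[C@H](c4ccc(OCc5ccccc5)c(OCc5ccccc5)c4)[C@@H]3O)c2O[C@@H]1c1cc(OCc5ccccc5)c(OCc5ccccc5)c(OCc5ccccc5)c1
F5 | step 10 | 1,5-bis(benzyloxy)-3-fluoro-2-iodobenzene | Fc1cc(OCc5ccccc5)cc(OCc5ccccc5)c1I
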